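## Retrosynthetic overview

- The target is 2-(5-hexadecylfuran-2-yl)acetic acid (C22H38O3). It is achiral, so no stereocentre needs to be set.
- The only disconnection is the furan C5–C16 bond. This gives a C5 furyl anion synergon with a hexadecyl cation equivalent.
- Commercial 2-furylacetic acid already carries the furan ring and the CH2CO2H side chain, so no ring is formed.
- The carboxylic acid is masked in situ as its lithium carboxylate. A second equivalent of n-BuLi lithiates C5, and the resulting dianion is alkylated with 1-iodohexadecane.

Assumptions: the SMILES chain is read as a linear n-hexadecyl group (16 carbons). Compound 1 is used as supplied, with no protecting group.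

## Route

**Step 1**
Reactants: **1** 2-(furan-2-yl)acetic acid; **2** 1-iodohexadecane
Product: **3** 2-(5-hexadecylfuran-2-yl)acetic acid (target)
Conditions:
- n-BuLi (2.1 equiv), TMEDA (2.1 equiv), THF, −78 °C → 0 °C, 1 h, to form the C5-lithio lithium carboxylate.
- Cool to −20 °C, add DMPU (co-solvent) and **2** (1.2 equiv), then warm to rt over 12 h.
- Quench with cold 10% aq. citric acid to pH ~3 and extract quickly with EtOAc.
- Purify by silica chromatography (hexane/EtOAc with 1% AcOH) or recrystallisation.

Reagents that add atoms: 1-iodohexadecane, CCCCCCCCCCCCCCCCI (its C16H33 group is incorporated).
Why: The first equivalent of n-BuLi gives the lithium carboxylate, which is much harder to deprotonate at the α-CH2 than the furan C5–H. The second equivalent therefore lithiates the furan α-position (C5), the most acidic ring C–H, by directed metalation. The resulting 2-furyllithium undergoes SN2 alkylation with the primary iodide, promoted by DMPU. Aqueous acidic work-up then reprotonates the carboxylate. No stereocentre is created.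

## Checks

- **Structure:** The product has a furan ring with CH2CO2H at C2 and an n-C16H33 group at C5. This matches CCCCCCCCCCCCCCCCc1ccc(CC(=O)O)o1. Atom balance: C6H6O3 (1) − 2H + C16H33 = C22H38O3.
- **Stereochemistry:** The target has none, and none is introduced.
- **Functional groups:**
  - The carboxylate protects the acid from attack by BuLi.
  - The furan survives organolithium conditions and is exposed only briefly to mild acid (pH ~3, cold) in the work-up.
  - The primary iodide reacts only with the aryllithium at −20 °C to rt.

## Compound list

1 | 2-(furan-2-yl)acetic acid | OC(=O)Cc1ccco1 | starting material
2 | 1-iodohexadecane | CCCCCCCCCCCCCCCCI | starting material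
3 | 2-(5-hexadecylfuran-2-yl)acetic acid | CCCCCCCCCCCCCCCCc1ccc(CC(=O)O)o1 | target

## Totals

Total steps: 1. Longest linear sequence: 1.

## Three steps most likely to fail

1. **Regioselective C5 lithiation instead of α-CH2 deprotonation (Step 1).**
   - Risk: the dianion forms at the α-carbon, giving 2-(furan-2-yl)octadecanoic acid, or over-lithiation occurs.
   - Fallback: a different approach in three steps from furan.
     - Lithiate furan and alkylate with 1-iodohexadecane to give 2-hexadecylfuran.
     - Friedel–Crafts acylation with ethyl chlorooxoacetate (SnCl4 or pyridine, CH2Cl2, 0 °C).
     - Wolff–Kishner reduction and ester saponification in one pot (N2H4, KOH, diethylene glycol, 140–180 °C) to give the acetic acid.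
2. **Alkylating the poorly soluble, aggregated dianion with a C16 iodide (Step 1).**
   - Risk: low conversion, or halogen–metal exchange giving 5-iodofuran and hexadecyllithium.
   - Fallback: a cross-coupling approach.
     - Brominate methyl 2-furylacetate with NBS at C5.
     - Negishi coupling with n-C16H33ZnBr (Pd-PEPPSI-IPr or Pd(OAc)2/CPhos, THF, rt).
     - LiOH hydrolysis to the acid.
3. **Acid sensitivity of the electron-rich 2,5-dialkylfuran during work-up and purification (Step 1).**
   - Risk: ring-opening or polymerisation on acidification or on silica.
   - Fallback: avoid the free acid until the end.
     - Carry the compound as its methyl ester, made by the Negishi route above.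
     - Purify the neutral ester on base-deactivated silica.
     - Hydrolyse at the end with LiOH (THF/H2O, rt), or use pig liver esterase at pH 7, so that no strong acid is ever used.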